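**Remark:** the target, 6-hydroxy-7-methoxy-3-[(2-oxo-2H-chromen-7-yl)oxy]-2H-chromen-2-one (C19H12O7), has no stereocentre or other stereogenic element, so the request for a single enantiomer puts no demand on the route.

## Structural features

- The molecule consists of two 2H-chromen-2-one (coumarin) bicycles joined only by one ether oxygen, which runs from C3 of the left unit (6-hydroxy-7-methoxy) to C7' of the right unit (umbelliferone type).
- There is no stereocentre and no stereogenic axis; apart from the methoxy carbon every carbon is sp2.
- The left benzene ring carries three oxygens: the lactone oxygen O1 at C8a, the methoxy group at C7 and the hydroxyl at C6. O1 and the C6 hydroxyl are para to each other, and C4a (which carries the pyranone carbon C4) is para to the C7 methoxy group and ortho to O1.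
- The left carbocycle is therefore 2-methoxyhydroquinone, acylated on one hydroxyl and C-alkenylated at its most electron-rich C–H carbon. This is the feature the key step exploits.
- The C3–O–C7' bond is an enol aryl ether on the α-carbon of an unsaturated lactone. C3 is not the electrophilic carbon of a coumarin (nucleophiles go to C4 or C2), so making this bond on an intact coumarin is the unusual part of the connectivity.
- Fragile groups: both lactones open with hydroxide, alkoxide or amines; the free para-oxygenated phenol is easily oxidised; C3=C4 is reducible.
- The real difficulty is twofold: the enol ether at C3, and placing OH at C6 and OMe at C7 (the reverse of the more common 7-hydroxy-6-methoxy pattern) without protecting-group traffic.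

## Logic of the disconnections

Route in one sentence: an acid-promoted C–H annulation of unprotected 5 with 4 closes the left pyranone ring of 7. This sentence does not fit either route usually drawn first (ether coupling of two intact coumarins, or condensation of a salicylaldehyde with an aryloxyacetic acid). The step settles the ring, the C4–C4a bond and the 6-OH/7-OMe regiochemistry in one operation and delivers the free phenol.

**7 ⇒ 4 + 5 (through 6).** The bonds cut are C4–C4a (aryl–vinyl C–C) and O1–C2 (lactone C–O) of the left unit. Cutting here removes the left bicycle completely and leaves an arene, 5, that needs no formyl group, no halogen and no protecting group. The three-carbon partner 4 already carries the right coumarin and the ether oxygen. The demand on the forward step is that the C–H carbon of 5 that is para to OMe and ortho to an OH is the nucleophile, and that this ortho OH closes the lactone. The intermediate 6 must not be diverted to O-linked or chromone products.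

**4 ⇒ 3.** The bond cut is the C=C bond that becomes C3=C4 of the target; the carbon that becomes C4 is added as a one-carbon unit at the formate oxidation level, with dimethylamine as the leaving group. This converts the sp3 O–CH2 carbon of 3 into the sp2 enol-ether carbon, so the difficult C(sp2)–O bond at C3 never has to be made by substitution at a vinylic carbon. The demand is a neutral, non-aqueous condensation that spares the lactone of 3.

**3 ⇒ 1 + 2.** The bond cut is O7'–CH2, the future O–C3 bond, made at the sp3 level by alkylation of the only phenolic OH of 1. The gain is that both starting materials are commodity chemicals. The demand is only mild base, so that the lactone and the ester stay intact.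

## Other disconnections considered

**Alternative 1:** (the first that comes to mind) Cut: the O–C3 bond between two intact coumarins. Forward key step: copper-mediated Ullmann-type C–O coupling of 1 with the 3-bromocoumarin A2, which would be made from isoscopoletin A1 by O-benzylation and C3 bromination. The coupling would give the benzyl ether A3, and debenzylation would follow. Grounds for preferring the chosen plan:
- C3 is a vinylic carbon α to the carbonyl and its halide is not activated for substitution.
- The hot basic phenoxide medium is expected to attack C4 and C2 instead, which opens the way to cine-substitution and to base-induced ring contraction of the 3-halocoumarin to a benzofuran-2-carboxylate (Perkin rearrangement).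
- Bromination of the electron-rich ring system would have to distinguish C3 from C5 and C8.
- The 6-OH/7-OMe pattern is bought with costly A1 and not built, and it needs a protecting group whose hydrogenolytic removal endangers C3=C4.
- The sequence is at least four steps against three.

**Alternative 2:** Cut: C3=C4 and O1–C2, that is, carbonyl olefination followed by lactonisation. Forward key step: Horner–Wadsworth–Emmons reaction of the salicylaldehyde A4 with the α-aryloxy phosphonoacetate A5 (which would come from 1 by Rh(II)-catalysed O–H insertion of triethyl diazophosphonoacetate). Lactonisation would give A3, and deprotection would follow. Grounds for preferring the chosen plan: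
- A4 is not a commodity; its formyl group and three differentiated oxygens have to be installed first.
- Only the olefin isomer with the aryl group cis to the ester can lactonise.
- The sequence would run to five or more steps.
- The chosen plan uses the same C2–C3 building block, but lets the unfunctionalised arene 5 react through its innate C–H nucleophilicity. The protecting-group-free Perkin form of this disconnection is kept only as a fallback.

**Alternative 3:** Cut: O–C3 as a dehydrogenative C–H/O–H coupling of two coumarin monomers, copying the presumed biosynthesis of 3,7'-linked bicoumarins. Forward key step: anodic (or one-electron chemical) oxidation of esculetin A6 in the presence of 1 to give the catechol A7, either by phenoxyl radical cross-coupling or by conjugate addition of 1 to the o-quinone of A6. Selective 7-O-methylation would follow. Grounds for preferring the chosen plan: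
- In the radical or quinone derived from A6, C3 is only one of three positions (C3, C5, C8) that carry spin or acceptor density.
- 1 is an ambident partner (O7, C8, C6, C3) and is prone to homocoupling.
- The catechol product is more easily oxidised than either monomer.
- For the actual substitution pattern of the target (A1, with OH at C6) the phenoxyl oxygen is not conjugated with C3 at all, so the biosynthetic logic of the 7-hydroxy congeners cannot be transferred.
- The step count is attractive, but nothing in the substrates secures the site selectivity.

Key step: step 3

## Route

**Step 1**
Reactants: 1 umbelliferone (7-hydroxy-2H-chromen-2-one); 2 ethyl bromoacetate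
Product: 3 ethyl 2-[(2-oxo-2H-chromen-7-yl)oxy]acetate
Conditions: K2CO3 (1.5 equiv), acetone, reflux
Reagents that add atoms: none
Why: Williamson ether synthesis; the single, fairly acidic phenol (vinylogous to the lactone carbonyl) is deprotonated by carbonate and alkylated by the activated primary bromide, while dry carbonate in acetone leaves the lactone and the ethyl ester untouched.

**Step 2**
Reactants: 3 ethyl 2-[(2-oxo-2H-chromen-7-yl)oxy]acetate
Product: 4 ethyl (Z)-3-(dimethylamino)-2-[(2-oxo-2H-chromen-7-yl)oxy]prop-2-enoate
Conditions: t-BuOCH(NMe2)2 (2 equiv), toluene, 100 °C, N2; volatiles removed in vacuo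
Reagents that add atoms: Bredereck's reagent (tert-butoxybis(dimethylamino)methane), CC(C)(C)OC(N(C)C)N(C)C
Why: Bredereck aminomethylenation of an ester methylene; the reagent ionises to a formamidinium tert-butoxide pair that deprotonates the O–CH2–CO2Et carbon and C-formylates it at the amidinium level, and loss of dimethylamine gives the push–pull enamino ester (NMe2 trans to the ester expected; the geometry is of no consequence later). No aqueous base or free alkoxide accumulates, so the coumarin lactone should survive.

**Step 3**
Reactants: 4 ethyl (Z)-3-(dimethylamino)-2-[(2-oxo-2H-chromen-7-yl)oxy]prop-2-enoate; 5 2-methoxybenzene-1,4-diol (methoxyhydroquinone, 1.3 equiv)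
Product: 7 6-hydroxy-7-methoxy-3-[(2-oxo-2H-chromen-7-yl)oxy]-2H-chromen-2-one, via ethyl (E)-3-(2,5-dihydroxy-4-methoxyphenyl)-2-[(2-oxo-2H-chromen-7-yl)oxy]prop-2-enoate 6 (not isolated)
Conditions: AcOH/TFA (10:1), degassed, Ar, 85 °C; product precipitated with water
Reagents that add atoms: none
Why: Protonation of the push–pull alkene of 4 at its α-carbon gives an α-aryloxy iminium ion, which is attacked by C5 of 5 in a Mannich/Friedel–Crafts step; loss of dimethylamine (held as its ammonium salt) gives the β-aryl acrylate 6. The hydroxyl ortho to the new C–C bond then attacks the ethyl ester (6-exo-trig acyl substitution, ethanol lost) and closes the left pyranone ring; the required geometry (aryl cis to the ester) is reached because the double bond of 6 can equilibrate under acid through the para-methoxy-stabilised benzylic cation, or because lactonisation already takes place at the amine-adduct stage before elimination. The closest known reaction type is the Pechmann condensation in its 3-(dimethylamino)propenoate variant, by which activated phenols and 2-acylamino-3-(dimethylamino)propenoates give 3-acylaminocoumarins in hot acetic acid. No stereocentre is formed. The step needs site selectivity on 5: C5 is activated by two oxygens (para to OMe, ortho to the C4 hydroxyl) and is unhindered, C3 is activated equally but flanked by two substituents, and C6 has only one ortho oxygen and is meta to the other two. Only the C4 hydroxyl of 5 is ortho to the new bond, so it becomes O1, the C1 hydroxyl stays free as the 6-OH and the methoxy group ends at C7; the regiochemistry that separates the target from its 7-hydroxy-6-methoxy isomer is thus fixed by the substrate and needs no protecting group. C- versus O-attack is settled because O-vinylation is reversible under acid while C-attack leads on irreversibly to the aromatic lactone, and chromone formation would need acylation of the arene by an unactivated ethyl ester. The umbelliferone ring and the product are deactivated by their lactone carbonyls and should not react further, and the C3 enol ether should resist acid because protonation at C4 would place a cation next to the lactone carbonyl.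

## Compound list

1 | umbelliferone (7-hydroxy-2H-chromen-2-one) | Oc1ccc2ccc(=O)oc2c1 | starting material
2 | ethyl bromoacetate | CCOC(=O)CBr | starting material
3 | ethyl 2-[(2-oxo-2H-chromen-7-yl)oxy]acetate | CCOC(=O)COc1ccc2ccc(=O)oc2c1 | intermediate
4 | ethyl (Z)-3-(dimethylamino)-2-[(2-oxo-2H-chromen-7-yl)oxy]prop-2-enoate | CCOC(=O)/C(Oc1ccc2ccc(=O)oc2c1)=C/N(C)C | intermediate
5 | 2-methoxybenzene-1,4-diol (methoxyhydroquinone) | COc1cc(O)ccc1O | starting material
6 | ethyl (E)-3-(2,5-dihydroxy-4-methoxyphenyl)-2-[(2-oxo-2H-chromen-7-yl)oxy]prop-2-enoate | CCOC(=O)/C(Oc1ccc2ccc(=O)oc2c1)=C\c1cc(O)c(OC)cc1O | intermediate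
7 | 6-hydroxy-7-methoxy-3-[(2-oxo-2H-chromen-7-yl)oxy]-2H-chromen-2-one | COc1cc2oc(=O)c(Oc3ccc4ccc(=O)oc4c3)cc2cc1O | target

## Step count and least certain steps

Total step count: 3. Longest linear sequence: 3 steps (1 → 3 → 4 → 7); 5 enters in the last step.

**Step 3 (key step).**
- What may go wrong:
  - The arene carbon may be too weakly nucleophilic toward protonated 4 in a carboxylic acid medium, so that hydrolysis of the enamine and reversible O-vinylation consume 4.
  - C-attack at the hindered C3 or at C6 of 5, or O-vinylation followed by acylative closure in the chromone manifold, would erode the regiochemical purity.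
  - Adventitious oxygen would oxidise 5 to the quinone, which then takes up nucleophiles.
- The constitution of 7 (coumarin versus chromone, 6-OH/7-OMe placement) should be confirmed by HMBC and NOE before scale-up.
- Fallback (sets out from 3, returns at 7). It replaces the C–H annulation of an unfunctionalised arene by an aldol-type ring closure on an arene whose formyl carbon is already in place, so the regiochemistry no longer depends on the innate reactivity of 5.
  - 3 is saponified (LiOH, THF–H2O, then HCl, which recloses any opened lactone) to 2-[(2-oxo-2H-chromen-7-yl)oxy]acetic acid F1.
  - Purchased 2-hydroxy-4-methoxybenzaldehyde F2 is hydroxylated para to its phenol by Elbs persulfate oxidation (K2S2O8, aq NaOH) through potassium 5-formyl-4-hydroxy-2-methoxyphenyl sulfate F3, whose acid hydrolysis gives 2,5-dihydroxy-4-methoxybenzaldehyde F4.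
  - Perkin–Oglialoro condensation of F1 with F4 (Ac2O, NaOAc, 160 °C) should give 7-methoxy-2-oxo-3-[(2-oxo-2H-chromen-7-yl)oxy]-2H-chromen-6-yl acetate F5.
  - Deacetylation (aq HCl, MeOH, reflux) then gives 7.

**Step 2.**
- What may go wrong: slow aminomethylenation of the only weakly acidic O–CH2 group, so that long heating is needed; during it, liberated dimethylamine may cause aminolysis of the ethyl ester or opening of the lactone.
- Fallback (sets out from 3, returns at 7, bypassing 4). It replaces the aminal condensation by an enolate route and the enamine electrophile by a formyl ester.
  - Crossed Claisen formylation of 3 (HCO2Et, NaH, THF, 0 °C, acidic work-up to reclose any opened lactone) gives ethyl (E)-3-hydroxy-2-[(2-oxo-2H-chromen-7-yl)oxy]prop-2-enoate F6, the enol form of the α-formyl ester.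
  - F6 is condensed with 5 in a classical Pechmann reaction (MeSO3H, 40 °C, Ar) to give 7.

**Step 1.**
- What may go wrong: partial opening of the lactone or hydrolysis of the ethyl ester if the carbonate is wet, and incomplete conversion of the poorly soluble phenoxide.
- Fallback (sets out from 1, returns at 3): Mitsunobu etherification of 1 with ethyl glycolate (PPh3, DIAD, THF, 0 °C to rt). It forms the same O–CH2 bond from the alcohol under neutral conditions and makes no new compound.

## Further compounds

F1 | step 3 | 2-[(2-oxo-2H-chromen-7-yl)oxy]acetic acid | OC(=O)COc1ccc2ccc(=O)oc2c1
F2 | step 3 | 2-hydroxy-4-methoxybenzaldehyde (purchased) | COc1ccc(C=O)c(O)c1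
F3 | step 3 | potassium 5-formyl-4-hydroxy-2-methoxyphenyl sulfate | COc1cc(O)c(C=O)cc1OS(=O)(=O)[O-].[K+]
F4 | step 3 | 2,5-dihydroxy-4-methoxybenzaldehyde | COc1cc(O)c(C=O)cc1O
F5 | step 3 | 7-methoxy-2-oxo-3-[(2-oxo-2H-chromen-7-yl)oxy]-2H-chromen-6-yl acetate | COc1cc2oc(=O)c(Oc3ccc4ccc(=O)oc4c3)cc2cc1OC(C)=O
F6 | step 2 | ethyl (E)-3-hydroxy-2-[(2-oxo-2H-chromen-7-yl)oxy]prop-2-enoate | CCOC(=O)/C(Oc1ccc2ccc(=O)oc2c1)=C\O
F0 | step 1 | none | none
A1 | alternative 1 | isoscopoletin (6-hydroxy-7-methoxy-2H-chromen-2-one) | COc1cc2oc(=O)ccc2cc1O
A2 | alternative 1 | 6-(benzyloxy)-3-bromo-7-methoxy-2H-chromen-2-one | COc1cc2oc(=O)c(Br)cc2cc1OCc1ccccc1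
A3 | alternative 1 | 6-(benzyloxy)-7-methoxy-3-[(2-oxo-2H-chromen-7-yl)oxy]-2H-chromen-2-one | COc1cc2oc(=O)c(Oc3ccc4ccc(=O)oc4c3)cc2cc1OCc1ccccc1
A4 | alternative 2 | 5-(benzyloxy)-2-hydroxy-4-methoxybenzaldehyde | COc1cc(O)c(C=O)cc1OCc1ccccc1
A5 | alternative 2 | ethyl 2-(diethoxyphosphoryl)-2-[(2-oxo-2H-chromen-7-yl)oxy]acetate (racemic) | CCOC(=O)C(Oc1ccc2ccc(=O)oc2c1)P(=O)(OCC)OCC
A6 | alternative 3 | esculetin (6,7-dihydroxy-2H-chromen-2-one) | Oc1cc2oc(=O)ccc2cc1O
A7 | alternative 3 | 6,7-dihydroxy-3-[(2-oxo-2H-chromen-7-yl)oxy]-2H-chromen-2-one | Oc1cc2oc(=O)c(Oc3ccc4ccc(=O)oc4c3)cc2cc1O
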